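**Retrosynthetic overview** (cyclohexanone numbering: C1 C=O, C2 C(CH3)–O, C3 CH–O, C4 CH2, C5 side-chain carbon, C6 CH–O-acyl)
- Endgame: both angelates go on last, onto the diol; the C6 oxygen comes from hydroxylation of the only enolisable position of the epoxy ketone.
- The oxirane (second ring formed) is cis to the C5 side chain, the face that alkaline peroxide or a halohydrin-type closure would not deliver. It is therefore placed by hydroxyl-directed epoxidation of the cis-allylic alcohol made from the enone, followed by re-oxidation.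
- Key disconnection (first ring formed): ring bonds C5–C6 and C2–C3 are made in one pot from an acyclic dienal and 3-oxopentanoic acid by catalyst-controlled decarboxylative Michael addition and intramolecular aldol condensation (formal [3+3]).
- Enabling feature: the ring carbonyl C1 lies between C6 and C2, so C6–C1–C2(CH3) is the chain of a β-keto acid that is nucleophilic at both α-carbons. C5–C4–C3 is the β-carbon, α-carbon and formyl carbon of an enal, and the 2-methyl-2,3-epoxycyclohexanone is a masked 2-methylcyclohex-2-enone.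
- Dienal: asymmetric allylboration of 2-bromoacrolein, silylation, cross-metathesis to the prenyl group, Suzuki coupling with a C3 enal unit.

Key step: step 7

Remark (assumption): the absolute sense of the allylboration and of the amine-catalysed Michael addition is taken from the accepted transition-state models; should either prove reversed, the enantiomeric reagent or catalyst is used.

**Step 1**
Reactants: 1 acrolein
Product: 3 2-bromoacrolein, via 2,3-dibromopropanal 2 (not isolated)
Conditions: Br2, CH2Cl2, −78 → 0 °C; then Et3N, 0 °C; used as a fresh solution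
Reagents that add atoms: bromine, BrBr
Why: Addition of bromine to the enal C=C and E1cB loss of HBr from the α-bromo aldehyde (bromination/dehydrobromination) give the α-bromo enal; no stereocentre is involved.

**Step 2**
Reactants: 3 2-bromoacrolein
Product: 5 (3S)-2-bromohexa-1,5-dien-3-ol, via borinate ester 4 (not isolated)
Conditions: (−)-Ipc2B(allyl) (commercial solution), Et2O, −78 °C; then 3 M NaOH, 30% H2O2, 0 °C → rt
Reagents that add atoms: (−)-B-allyldiisopinocampheylborane, C=CCB([C@@H]1C[C@@H]2C[C@H]([C@H]1C)C2(C)C)[C@@H]1C[C@@H]2C[C@H]([C@H]1C)C2(C)C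
Why: Brown allylboration through a closed chair transition state, in which the isopinocampheyl groups derived from (+)-α-pinene should deliver the allyl group to the Si face of the aldehyde and so give the (S)-carbinol.

**Step 3**
Reactants: 5 (3S)-2-bromohexa-1,5-dien-3-ol
Product: 6 {[(3S)-2-bromohexa-1,5-dien-3-yl]oxy}(tert-butyl)dimethylsilane
Conditions: TBSCl, imidazole, DMF, rt
Reagents that add atoms: tert-butyldimethylsilyl chloride, CC(C)(C)[Si](C)(C)Cl
Why: Standard silylation of a secondary alcohol; the ether should survive the amine, hydride and enolate steps and keeps the later vanadium epoxidation away from the exocyclic alkene.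

**Step 4**
Reactants: 6 {[(3S)-2-bromohexa-1,5-dien-3-yl]oxy}(tert-butyl)dimethylsilane
Product: 7 {[(3S)-2-bromo-6-methylhepta-1,5-dien-3-yl]oxy}(tert-butyl)dimethylsilane
Conditions: Grubbs II (5 mol %), 2-methyl-2-butene/CH2Cl2, 40 °C
Reagents that add atoms: 2-methyl-2-butene, CC=C(C)C
Why: Olefin cross-metathesis of the monosubstituted alkene with excess 2-methyl-2-butene installs the prenyl terminus, while the hindered, electron-poor 1,1-disubstituted bromoalkene should stay out of the cycle; the stereocentre is untouched.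

**Step 5**
Reactants: 7 {[(3S)-2-bromo-6-methylhepta-1,5-dien-3-yl]oxy}(tert-butyl)dimethylsilane; 8 (E)-2-(3,3-diethoxyprop-1-en-1-yl)-4,4,5,5-tetramethyl-1,3,2-dioxaborolane
Product: 10 (2E,5S)-5-(tert-butyldimethylsilyloxy)-8-methyl-4-methylidenenona-2,7-dienal, via diethyl acetal 9 (not isolated)
Conditions: Pd(dppf)Cl2 (5 mol %), K3PO4, THF/H2O, 50 °C; then 1 M HCl, THF, 0 °C, short
Reagents that add atoms: water, O
Why: Suzuki–Miyaura coupling of the alkenyl bromide with the (E)-alkenylboronate proceeds with retention of alkene geometry, and brief aqueous acid hydrolyses the allylic acetal to the (E)-enal without touching the silyl ether.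

**Step 6**
Reactants: 11 ethyl 3-oxopentanoate
Product: 13 3-oxopentanoic acid, via sodium 3-oxopentanoate 12 (not isolated)
Conditions: 1 M NaOH, H2O, rt; then HCl, 0 °C, Et2O extraction; used at once
Reagents that add atoms: sodium hydroxide, [Na+].[OH-]
Why: Saponification of the β-keto ester and cold acidification give the β-keto acid, which is used immediately because it loses CO2 on standing.

**Step 7**
Reactants: 10 (2E,5S)-5-(tert-butyldimethylsilyloxy)-8-methyl-4-methylidenenona-2,7-dienal; 13 3-oxopentanoic acid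
Product: 15 (5R)-5-[(3S)-3-(tert-butyldimethylsilyloxy)-6-methylhepta-1,5-dien-2-yl]-2-methylcyclohex-2-en-1-one, via keto aldehyde 14 (not isolated)
Conditions: (S)-α,α-diphenylprolinol trimethylsilyl ether (20 mol %), CHCl3, 0 °C → rt; then pyrrolidine (30 mol %), AcOH (30 mol %), 45 °C, same pot
Reagents that add atoms: none
Why: The (S)-prolinol silyl ether condenses with 10 to the s-trans E-iminium ion, the enol of 13 adds through its C2 to the β-carbon on the face away from the CPh2(OTMS) group and loses CO2 to give keto aldehyde 14 (first ring bond, between the future acyloxy-bearing carbon and the side-chain-bearing carbon), after which the ketone enolises towards its ethyl CH2 and condenses with the aldehyde (second ring bond, formed as the C=C that later carries the oxirane). The closest known reaction type is the prolinol-silyl-ether-catalysed Michael addition of β-keto esters or β-keto acids to enals followed by intramolecular aldol condensation, a catalytic enantioselective Robinson-type [3+3] route to 5-substituted cyclohex-2-enones. The one ring closed is the cyclohexenone, by a 6-(enolendo)-exo-trig aldol addition and E1cB loss of water; the other aldol pairings would give four-membered rings and do not compete. The one new stereocentre (the ring carbon bearing the side chain, R in 14 and 15 by the CIP rules, with the spatial arrangement required in 22) is set by the catalyst through shielding of one face of the iminium ion, and the remote silyloxy centre is not expected to override it. The step needs 1,4- and not 1,6-addition to the dienyl iminium ion: the unsubstituted β-carbon carries the larger LUMO coefficient, the branched silyloxyalkyl group on the inner diene carbon twists the terminal methylene out of conjugation, and the dienal has no γ-hydrogen, so no dienamine can form. The product should not racemise because its stereocentre is not enolisable.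

**Step 8**
Reactants: 15 (5R)-5-[(3S)-3-(tert-butyldimethylsilyloxy)-6-methylhepta-1,5-dien-2-yl]-2-methylcyclohex-2-en-1-one
Product: 16 (1R,5R)-5-[(3S)-3-(tert-butyldimethylsilyloxy)-6-methylhepta-1,5-dien-2-yl]-2-methylcyclohex-2-en-1-ol (OH cis to the side chain)
Conditions: NaBH4, CeCl3·7H2O, MeOH, −78 °C
Reagents that add atoms: none
Why: Luche 1,2-reduction, in which axial hydride delivery to the half-chair with the side chain equatorial should give the pseudo-equatorial alcohol cis to the side chain, as in the reduction of carvone to cis-carveol.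

**Step 9**
Reactants: 16 (1R,5R)-5-[(3S)-3-(tert-butyldimethylsilyloxy)-6-methylhepta-1,5-dien-2-yl]-2-methylcyclohex-2-en-1-ol
Product: 17 (1R,2R,4S,6S)-4-[(3S)-3-(tert-butyldimethylsilyloxy)-6-methylhepta-1,5-dien-2-yl]-1-methyl-7-oxabicyclo[4.1.0]heptan-2-ol (oxirane, OH and side chain all cis)
Conditions: VO(acac)2 (5 mol %), t-BuOOH (decane), CH2Cl2, 0 °C → rt
Reagents that add atoms: tert-butyl hydroperoxide, CC(C)(C)OO
Why: Vanadium-catalysed hydroxyl-directed epoxidation should deliver oxygen to the ring alkene on the face of the allylic OH, that is cis to the side chain (both oxirane centres), and leave the silyl-protected exocyclic alkene and the prenyl alkene alone.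

**Step 10**
Reactants: 17 (1R,2R,4S,6S)-4-[(3S)-3-(tert-butyldimethylsilyloxy)-6-methylhepta-1,5-dien-2-yl]-1-methyl-7-oxabicyclo[4.1.0]heptan-2-ol
Product: 18 (1S,4R,6S)-4-[(3S)-3-(tert-butyldimethylsilyloxy)-6-methylhepta-1,5-dien-2-yl]-1-methyl-7-oxabicyclo[4.1.0]heptan-2-one (oxirane cis to the side chain)
Conditions: Dess–Martin periodinane, NaHCO3, CH2Cl2, 0 °C → rt
Reagents that add atoms: none
Why: Dess–Martin oxidation of the secondary epoxy alcohol to the ketone under buffered conditions that should not disturb the oxirane or any stereocentre.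

**Step 11**
Reactants: 18 (1S,4R,6S)-4-[(3S)-3-(tert-butyldimethylsilyloxy)-6-methylhepta-1,5-dien-2-yl]-1-methyl-7-oxabicyclo[4.1.0]heptan-2-one
Product: 20 (1S,3S,4S,6S)-4-[(3S)-3-(tert-butyldimethylsilyloxy)-6-methylhepta-1,5-dien-2-yl]-3-hydroxy-1-methyl-7-oxabicyclo[4.1.0]heptan-2-one, via potassium enolate 19 (not isolated)
Conditions: KHMDS, THF, −78 °C; then 2-(phenylsulfonyl)-3-phenyloxaziridine, −78 °C; AcOH quench
Reagents that add atoms: 2-(phenylsulfonyl)-3-phenyloxaziridine, O=S(=O)(c1ccccc1)N1OC1c1ccccc1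
Why: Davis oxidation of the only possible enolate (the oxirane carbon on the other side of the carbonyl has no hydrogen), in which the oxaziridine should approach anti to the adjacent side chain and to the oxirane oxygen and so place the hydroxyl trans to both.

**Step 12**
Reactants: 20 (1S,3S,4S,6S)-4-[(3S)-3-(tert-butyldimethylsilyloxy)-6-methylhepta-1,5-dien-2-yl]-3-hydroxy-1-methyl-7-oxabicyclo[4.1.0]heptan-2-one
Product: 21 (1S,3S,4S,6S)-3-hydroxy-4-[(3S)-3-hydroxy-6-methylhepta-1,5-dien-2-yl]-1-methyl-7-oxabicyclo[4.1.0]heptan-2-one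
Conditions: HF·pyridine, pyridine, THF, 0 °C → rt
Reagents that add atoms: none
Why: Fluoride cleavage of the secondary silyl ether under buffered conditions that should spare the epoxy ketone and the α-ketol.

**Step 13**
Reactants: 21 (1S,3S,4S,6S)-3-hydroxy-4-[(3S)-3-hydroxy-6-methylhepta-1,5-dien-2-yl]-1-methyl-7-oxabicyclo[4.1.0]heptan-2-one
Product: 22 (1S,3S,4S,6S)-4-[(3S)-3-(angeloyloxy)-6-methylhepta-1,5-dien-2-yl]-1-methyl-2-oxo-7-oxabicyclo[4.1.0]heptan-3-yl (Z)-2-methylbut-2-enoate (CNP0271744.2)
Conditions: angelic acid, 2,4,6-trichlorobenzoyl chloride, Et3N, toluene, rt; then 21, toluene, 75 °C (no DMAP)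
Reagents that add atoms: angelic acid, C/C=C(/C)C(=O)O
Why: Yamaguchi-type acylation of both secondary alcohols with the preformed mixed anhydride, run without a nucleophilic catalyst so that the (Z)-alkene should not isomerise to the tiglate; no stereocentre is touched.

**Compound list**
1 | acrolein | C=CC=O | starting material
2 | 2,3-dibromopropanal (racemic) | O=CC(Br)CBr | intermediate
3 | 2-bromoacrolein | C=C(Br)C=O | intermediate
4 | B-[(3S)-2-bromohexa-1,5-dien-3-yloxy]diisopinocampheylborane (borinate ester) | C=C(Br)[C@H](CC=C)OB([C@@H]1C[C@@H]2C[C@H]([C@H]1C)C2(C)C)[C@@H]1C[C@@H]2C[C@H]([C@H]1C)C2(C)C | intermediate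
5 | (3S)-2-bromohexa-1,5-dien-3-ol | C=C(Br)[C@H](CC=C)O | intermediate
6 | {[(3S)-2-bromohexa-1,5-dien-3-yl]oxy}(tert-butyl)dimethylsilane | C=C(Br)[C@H](CC=C)O[Si](C)(C)C(C)(C)C | intermediate
7 | {[(3S)-2-bromo-6-methylhepta-1,5-dien-3-yl]oxy}(tert-butyl)dimethylsilane | C=C(Br)[C@H](CC=C(C)C)O[Si](C)(C)C(C)(C)C | intermediate
8 | (E)-2-(3,3-diethoxyprop-1-en-1-yl)-4,4,5,5-tetramethyl-1,3,2-dioxaborolane | CCOC(OCC)/C=C/B1OC(C)(C)C(C)(C)O1 | starting material
9 | (2E,5S)-5-(tert-butyldimethylsilyloxy)-1,1-diethoxy-8-methyl-4-methylidenenona-2,7-diene (diethyl acetal of 10) | CCOC(OCC)/C=C/C(=C)[C@H](CC=C(C)C)O[Si](C)(C)C(C)(C)C | intermediate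
10 | (2E,5S)-5-(tert-butyldimethylsilyloxy)-8-methyl-4-methylidenenona-2,7-dienal | O=C/C=C/C(=C)[C@H](CC=C(C)C)O[Si](C)(C)C(C)(C)C | intermediate
11 | ethyl 3-oxopentanoate | CCOC(=O)CC(=O)CC | starting material
12 | sodium 3-oxopentanoate | [Na+].[O-]C(=O)CC(=O)CC | intermediate
13 | 3-oxopentanoic acid | OC(=O)CC(=O)CC | intermediate
14 | (3R)-3-[(3S)-3-(tert-butyldimethylsilyloxy)-6-methylhepta-1,5-dien-2-yl]-5-oxoheptanal | C=C([C@H](CC=C(C)C)O[Si](C)(C)C(C)(C)C)[C@@H](CC(=O)CC)CC=O | intermediate
15 | (5R)-5-[(3S)-3-(tert-butyldimethylsilyloxy)-6-methylhepta-1,5-dien-2-yl]-2-methylcyclohex-2-en-1-one | C=C([C@H](CC=C(C)C)O[Si](C)(C)C(C)(C)C)[C@@H]1CC=C(C)C(=O)C1 | intermediate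
16 | (1R,5R)-5-[(3S)-3-(tert-butyldimethylsilyloxy)-6-methylhepta-1,5-dien-2-yl]-2-methylcyclohex-2-en-1-ol | C=C([C@H](CC=C(C)C)O[Si](C)(C)C(C)(C)C)[C@@H]1CC=C(C)[C@H](O)C1 | intermediate
17 | (1R,2R,4S,6S)-4-[(3S)-3-(tert-butyldimethylsilyloxy)-6-methylhepta-1,5-dien-2-yl]-1-methyl-7-oxabicyclo[4.1.0]heptan-2-ol | C=C([C@H](CC=C(C)C)O[Si](C)(C)C(C)(C)C)[C@@H]1C[C@@H]2O[C@]2(C)[C@H](O)C1 | intermediate
18 | (1S,4R,6S)-4-[(3S)-3-(tert-butyldimethylsilyloxy)-6-methylhepta-1,5-dien-2-yl]-1-methyl-7-oxabicyclo[4.1.0]heptan-2-one | C=C([C@H](CC=C(C)C)O[Si](C)(C)C(C)(C)C)[C@@H]1C[C@@H]2O[C@]2(C)C(=O)C1 | intermediate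
19 | potassium enolate of 18 (enolate C=C between the carbonyl carbon and the former CH2) | [K+].C=C([C@H](CC=C(C)C)O[Si](C)(C)C(C)(C)C)[C@@H]1C[C@@H]2O[C@]2(C)C([O-])=C1 | intermediate
20 | (1S,3S,4S,6S)-4-[(3S)-3-(tert-butyldimethylsilyloxy)-6-methylhepta-1,5-dien-2-yl]-3-hydroxy-1-methyl-7-oxabicyclo[4.1.0]heptan-2-one (the change of descriptor at C4 from 18 is a CIP priority effect only) | C=C([C@H](CC=C(C)C)O[Si](C)(C)C(C)(C)C)[C@@H]1C[C@@H]2O[C@]2(C)C(=O)[C@H]1O | intermediate
21 | (1S,3S,4S,6S)-3-hydroxy-4-[(3S)-3-hydroxy-6-methylhepta-1,5-dien-2-yl]-1-methyl-7-oxabicyclo[4.1.0]heptan-2-one | C=C([C@H](CC=C(C)C)O)[C@@H]1C[C@@H]2O[C@]2(C)C(=O)[C@H]1O | intermediate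
22 | (1S,3S,4S,6S)-4-[(3S)-3-(angeloyloxy)-6-methylhepta-1,5-dien-2-yl]-1-methyl-2-oxo-7-oxabicyclo[4.1.0]heptan-3-yl (Z)-2-methylbut-2-enoate | C=C([C@H](CC=C(C)C)OC(=O)/C(C)=C\C)[C@@H]1C[C@@H]2O[C@]2(C)C(=O)[C@H]1OC(=O)/C(C)=C\C | target

**Count**
Total steps: 13. Longest linear sequence: 12 (steps 1–5 and 7–13; step 6 is a one-step side branch).

**Steps most likely to fail**

Step 7. The keto acid may add to the terminal methylene carbon of the dienyl iminium ion (1,6-addition), or the dienal may oligomerise, instead of the wanted 1,4-addition. The fallback sets out from 7 and comes back at 15. Palladium-catalysed Miyaura borylation of bromide 7 (B2pin2, PdCl2(PPh3)2, KOPh, toluene) would give the alkenylboronate F1. Rhodium-catalysed asymmetric 1,4-addition (Hayashi–Miyaura, [Rh(cod)OH]2/(R)-BINAP, aqueous dioxane) of F1 to racemic 6-methylcyclohex-2-en-1-one F2 would give the 3-alkenyl-6-methylcyclohexanone F3, with the ring stereocentre under catalyst control and the methyl-bearing centre lost later. Thermodynamic silylation (TMSCl, NaI, Et3N, MeCN) would give the more substituted silyl enol ether F4, and Saegusa–Ito dehydrogenation (Pd(OAc)2, MeCN) would give enone 15.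

Step 11. The enolate of the α,β-epoxy ketone may decompose (Favorskii-type ring contraction or opening of the oxirane), add to the sulfonimine by-product, or be oxidised with poor facial control. The fallback sets out from 15 and comes back at 21; it hydroxylates before the oxirane exists. The cross-conjugated kinetic enolate of enone 15 (LDA, THF, −78 °C) with the same oxaziridine would give the trans-6-hydroxy enone F5. TBSOTf/2,6-lutidine would give the bis-silyl ether F6. Luche reduction would give the allylic alcohol F7 (OH cis to the side chain, trans to the silyloxy group). VO(acac)2/t-BuOOH would give the epoxy alcohol F8, Dess–Martin oxidation the epoxy ketone F9, and HF·pyridine would remove both silyl groups to give diol 21.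

Step 13. The angelate may isomerise to the tiglate during acyl transfer, and the centre next to the ketone may epimerise or undergo α-ketol rearrangement under base and heat. The fallback sets out from 21 and comes back at 22; it builds the (Z)-alkenes after the ester bonds exist. Esterification of both hydroxyls with 2-[bis(2,2,2-trifluoroethoxy)phosphoryl]propanoic acid (DIC, cat. DMAP, CH2Cl2, 0 °C) would give the bis(phosphonopropionate) F10. Still–Gennari olefination with acetaldehyde (KHMDS, 18-crown-6, THF, −78 °C) would then give both (Z)-2-methylbut-2-enoates, that is 22.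

**Further compounds**
F1 | step 7 | tert-butyldimethyl{[(3S)-6-methyl-2-(4,4,5,5-tetramethyl-1,3,2-dioxaborolan-2-yl)hepta-1,5-dien-3-yl]oxy}silane | C=C(B1OC(C)(C)C(C)(C)O1)[C@H](CC=C(C)C)O[Si](C)(C)C(C)(C)C
F2 | step 7 | 6-methylcyclohex-2-en-1-one (racemic) | CC1CCC=CC1=O
F3 | step 7 | (3R)-3-[(3S)-3-(tert-butyldimethylsilyloxy)-6-methylhepta-1,5-dien-2-yl]-6-methylcyclohexan-1-one (mixture at C6) | C=C([C@H](CC=C(C)C)O[Si](C)(C)C(C)(C)C)[C@@H]1CCC(C)C(=O)C1
F4 | step 7 | trimethylsilyl enol ether of F3 (more substituted enol, C=C to the methyl-bearing carbon) | C=C([C@H](CC=C(C)C)O[Si](C)(C)C(C)(C)C)[C@@H]1CCC(C)=C(O[Si](C)(C)C)C1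
F5 | step 11 | (5S,6S)-5-[(3S)-3-(tert-butyldimethylsilyloxy)-6-methylhepta-1,5-dien-2-yl]-6-hydroxy-2-methylcyclohex-2-en-1-one (OH trans to the side chain) | C=C([C@H](CC=C(C)C)O[Si](C)(C)C(C)(C)C)[C@@H]1CC=C(C)C(=O)[C@H]1O
F6 | step 11 | tert-butyldimethylsilyl ether of F5 at the ring hydroxyl | C=C([C@H](CC=C(C)C)O[Si](C)(C)C(C)(C)C)[C@@H]1CC=C(C)C(=O)[C@H]1O[Si](C)(C)C(C)(C)C
F7 | step 11 | allylic alcohol from F6 (OH cis to the side chain, trans to the ring silyloxy group) | C=C([C@H](CC=C(C)C)O[Si](C)(C)C(C)(C)C)[C@@H]1CC=C(C)[C@H](O)[C@H]1O[Si](C)(C)C(C)(C)C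
F8 | step 11 | epoxy alcohol from F7 (oxirane cis to OH and side chain) | C=C([C@H](CC=C(C)C)O[Si](C)(C)C(C)(C)C)[C@@H]1C[C@@H]2O[C@]2(C)[C@H](O)[C@H]1O[Si](C)(C)C(C)(C)C
F9 | step 11 | bis-silyl ether of diol 21 (epoxy ketone) | C=C([C@H](CC=C(C)C)O[Si](C)(C)C(C)(C)C)[C@@H]1C[C@@H]2O[C@]2(C)C(=O)[C@H]1O[Si](C)(C)C(C)(C)C
F10 | step 13 | bis{2-[bis(2,2,2-trifluoroethoxy)phosphoryl]propanoate} of diol 21 (mixture at the two phosphonate-bearing carbons) | C=C([C@H](CC=C(C)C)OC(=O)C(C)P(=O)(OCC(F)(F)F)OCC(F)(F)F)[C@@H]1C[C@@H]2O[C@]2(C)C(=O)[C@H]1OC(=O)C(C)P(=O)(OCC(F)(F)F)OCC(F)(F)F
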